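The oxane ring (O1, C2 gem-dimethyl, C3 CHBr, C4, C5, C6) is cut at O1–C6 and C3–C4. Both bonds are made in one flask from a tertiary allylic pinacol boronate whose boron-bearing carbon is the future C6: 9-BBN hydroboration of its vinyl group, B-alkyl Suzuki–Miyaura coupling with 1-bromo-2-methylpropene (C3–C4) and stereoretentive peroxide oxidation of the C–B bond (O1–C6). The step exploits the 1,3-relation between the fully substituted C6 and the C4 methylene. The tertiary alcohol formed then closes the oxane by 6-endo bromoetherification, and the trans-diaxial Br/Cl pair of the cyclohexane is drawn from a ring epoxide carried from (S)-limonene.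

Key step: step 7

Assumption: in step 6 the sense of the copper-catalysed γ-borylation is dictated by the chiral NHC ligand, whose enantiomer is chosen to give the R-configured boronate 9 and is taken to override the remote ring stereocentres.

Step 1
Reactants: 1 (S)-(−)-limonene
Product: 3 trans-limonene 1,2-oxide (oxirane oxygen cis to the isopropenyl group), via bromohydrin 2 (not isolated)
Conditions: NBS, acetone–H2O, 0 °C; then aq. NaOH, rt
Reagents that add atoms: water, O
Why: Bromohydrin formation followed by base-induced epoxide closure: NBS attacks the more electron-rich trisubstituted ring alkene, water opens the bromonium ion at the tertiary carbon in the trans-diaxial (Fürst–Plattner) sense and the alkoxide then displaces bromide with inversion, so that both new ring stereocentres are set by the existing limonene centre.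

Step 2
Reactants: 3 trans-limonene 1,2-oxide
Product: 4 epoxy methyl ketone
Conditions: O3, CH2Cl2–MeOH, −78 °C; then Me2S, −78 °C → rt
Reagents that add atoms: ozone, [O-][O+]=O
Why: Ozonolysis with reductive work-up cleaves the only remaining alkene to the methyl ketone and should leave the epoxide and the ring stereocentres untouched.

Step 3
Reactants: 4 epoxy methyl ketone; 5 triethyl phosphonoacetate
Product: 6 (E)-enoate
Conditions: 5, NaH, THF, 0 °C (anion pre-formed); then 4, 0 → 60 °C; chromatography
Reagents that add atoms: none
Why: Horner–Wadsworth–Emmons olefination should favour the E-enoate (ester trans to the bulky ring substituent), the pre-formed, weakly basic phosphonate anion avoiding epimerisation of the enolisable centre next to the ketone and the minor Z isomer being removed so that step 6 sees one alkene geometry.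

Step 4
Reactants: 6 (E)-enoate
Product: 7 (E)-allylic alcohol
Conditions: i-Bu2AlH, CH2Cl2, −78 °C; aq. KNaC4H4O6
Reagents that add atoms: none
Why: 1,2-Reduction of the conjugated ester with i-Bu2AlH at low temperature should give the E-allylic alcohol without opening the trisubstituted epoxide.

Step 5
Reactants: 7 (E)-allylic alcohol
Product: 8 allylic methyl carbonate
Conditions: ClCO2Me, pyridine, CH2Cl2, 0 °C
Reagents that add atoms: methyl chloroformate, COC(=O)Cl
Why: Acylation of the primary allylic alcohol installs the carbonate leaving group needed for copper-catalysed allylic substitution.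

Step 6
Reactants: 8 allylic methyl carbonate
Product: 9 tertiary allylic pinacol boronate
Conditions: B2pin2, Cu(OTf)2 (5 mol%), chiral sulfonate-bearing imidazolinium salt (NHC precursor, 6 mol%), NaOMe (30 mol%), DME, −30 °C
Reagents that add atoms: bis(pinacolato)diboron, CC1(C)OB(OC1(C)C)B1OC(C)(C)C(C)(C)O1
Why: Copper-catalysed enantioselective allylic substitution (SN2′) delivers a boryl-copper nucleophile to the γ-carbon of the E-trisubstituted allylic carbonate with loss of methyl carbonate, the chiral NHC ligand selecting the alkene face so that the boron-bearing quaternary centre is formed with R configuration (catalyst control).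

Step 7
Reactants: 9 tertiary allylic pinacol boronate; 10 1-bromo-2-methylprop-1-ene
Product: 13 ring-epoxidised (S,S)-α-bisabolol, via alkylborane 11 (not isolated), via tertiary boronate 12 (not isolated)
Conditions: 9-BBN, THF, 0 °C → rt; then 10, Pd(dppf)Cl2 (5 mol%), aq. K3PO4, DMF, 50 °C; then NaOH, H2O2, 0 °C → rt
Reagents that add atoms: hydrogen peroxide, OO
Why: 9-BBN adds anti-Markovnikov to the monosubstituted vinyl group to give the primary alkylborane 11, palladium-catalysed B-alkyl Suzuki–Miyaura coupling (oxidative addition of 10, base-assisted transmetalation of the primary alkyl group, reductive elimination) forms the future C3–C4 bond of the oxane, and alkaline hydrogen peroxide then converts the tertiary C–B bond of 12 into the C6–O1 bond by 1,2-migration of carbon from boron to oxygen. The closest known reaction types are the one-pot hydroboration/B-alkyl Suzuki–Miyaura coupling and the stereoretentive oxidation of tertiary pinacol boronates. No ring is closed in this step. No new stereocentre is created: the configuration fixed at C6 in step 6 is carried into the carbinol with retention, because the migrating carbon keeps its geometry (the descriptor changes from R to S only through the priority change from B to O). The step needs chemoselectivity between the two boron centres, and the substrate secures it, since only the primary B-alkyl-9-BBN unit transmetalates to palladium while the hindered tertiary pinacol boronate stays inert until peroxide is added. The trisubstituted epoxide should tolerate all three stages (neutral borane, aqueous phosphate, basic peroxide).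

Step 8
Reactants: 13 ring-epoxidised (S,S)-α-bisabolol
Product: 14 bromo-oxane epoxide
Conditions: 2,4,4,6-tetrabromocyclohexa-2,5-dienone, CH3NO2, 0 °C, dark
Reagents that add atoms: 2,4,4,6-tetrabromocyclohexa-2,5-dienone, O=C1C(Br)=CC(Br)(Br)C=C1Br
Why: Bromoetherification: the bromonium ion of the side-chain alkene is opened at its tertiary carbon by the tertiary hydroxyl in a 6-endo (Markovnikov) chair transition state with the bulky ring substituent on C6 equatorial, and anti addition places bromine equatorial on C3, trans to that substituent, so that C3 is set by the existing C6 centre.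

Step 9
Reactants: 14 bromo-oxane epoxide
Product: 15 chlorohydrin
Conditions: LiCl, AcOH, THF, rt
Reagents that add atoms: lithium chloride, [Li+].[Cl-]
Why: Nucleophilic epoxide opening by chloride: for this epoxide diastereomer the trans-diaxial (Fürst–Plattner) pathway coincides with attack at the less substituted carbon, so chloride should enter the secondary carbon with inversion and leave the axial tertiary alcohol unchanged.

Step 10
Reactants: 15 chlorohydrin
Product: 16 target bromochloride
Conditions: Me3SiBr, CH2Cl2, −20 °C → 0 °C
Reagents that add atoms: bromotrimethylsilane, C[Si](C)(C)Br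
Why: SN1-type substitution with anchimeric assistance: ionisation of the silylated axial tertiary hydroxyl is assisted by the antiperiplanar axial chlorine, and bromide should open the bridged chloronium ion at the tertiary carbon from the face the oxygen occupied, giving the tertiary bromide with retention and the trans-diaxial Br/Cl pair.

Compound list
1 | (S)-(−)-limonene, (4S)-1-methyl-4-(prop-1-en-2-yl)cyclohex-1-ene | C=C(C)[C@H]1CCC(C)=CC1 | starting material
2 | (1R,2R,4S)-2-bromo-1-methyl-4-(prop-1-en-2-yl)cyclohexan-1-ol (trans-diaxial bromohydrin) | C=C(C)[C@H]1CC[C@@](C)(O)[C@H](Br)C1 | intermediate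
3 | trans-limonene 1,2-oxide, (1R,4S,6S)-1-methyl-4-(prop-1-en-2-yl)-7-oxabicyclo[4.1.0]heptane | C=C(C)[C@H]1CC[C@@]2(C)O[C@H]2C1 | intermediate
4 | 1-[(1S,3S,6R)-6-methyl-7-oxabicyclo[4.1.0]heptan-3-yl]ethan-1-one | CC(=O)[C@H]1CC[C@@]2(C)O[C@H]2C1 | intermediate
5 | triethyl phosphonoacetate | CCOC(=O)CP(=O)(OCC)OCC | starting material
6 | ethyl (2E)-3-[(1S,3S,6R)-6-methyl-7-oxabicyclo[4.1.0]heptan-3-yl]but-2-enoate | CCOC(=O)/C=C(\C)[C@H]1CC[C@@]2(C)O[C@H]2C1 | intermediate
7 | (2E)-3-[(1S,3S,6R)-6-methyl-7-oxabicyclo[4.1.0]heptan-3-yl]but-2-en-1-ol | OC/C=C(\C)[C@H]1CC[C@@]2(C)O[C@H]2C1 | intermediate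
8 | methyl (2E)-3-[(1S,3S,6R)-6-methyl-7-oxabicyclo[4.1.0]heptan-3-yl]but-2-en-1-yl carbonate | COC(=O)OC/C=C(\C)[C@H]1CC[C@@]2(C)O[C@H]2C1 | intermediate
9 | 4,4,5,5-tetramethyl-2-{(2R)-2-[(1S,3S,6R)-6-methyl-7-oxabicyclo[4.1.0]heptan-3-yl]but-3-en-2-yl}-1,3,2-dioxaborolane | C=C[C@](C)(B1OC(C)(C)C(C)(C)O1)[C@H]1CC[C@@]2(C)O[C@H]2C1 | intermediate
10 | 1-bromo-2-methylprop-1-ene | CC(C)=CBr | starting material
11 | 9-{(3R)-3-[(1S,3S,6R)-6-methyl-7-oxabicyclo[4.1.0]heptan-3-yl]-3-(4,4,5,5-tetramethyl-1,3,2-dioxaborolan-2-yl)butyl}-9-borabicyclo[3.3.1]nonane | C(C[C@](C)(B1OC(C)(C)C(C)(C)O1)[C@H]1CC[C@@]2(C)O[C@H]2C1)B1C2CCCC1CCC2 | intermediate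
12 | 4,4,5,5-tetramethyl-2-{(2R)-6-methyl-2-[(1S,3S,6R)-6-methyl-7-oxabicyclo[4.1.0]heptan-3-yl]hept-5-en-2-yl}-1,3,2-dioxaborolane | CC(C)=CCC[C@](C)(B1OC(C)(C)C(C)(C)O1)[C@H]1CC[C@@]2(C)O[C@H]2C1 | intermediate
13 | (2S)-6-methyl-2-[(1S,3S,6R)-6-methyl-7-oxabicyclo[4.1.0]heptan-3-yl]hept-5-en-2-ol (ring-epoxidised (S,S)-α-bisabolol) | CC(C)=CCC[C@](C)(O)[C@H]1CC[C@@]2(C)O[C@H]2C1 | intermediate
14 | (3R,6S)-3-bromo-2,2,6-trimethyl-6-[(1S,3S,6R)-6-methyl-7-oxabicyclo[4.1.0]heptan-3-yl]oxane | CC1(C)O[C@](C)([C@H]2CC[C@@]3(C)O[C@H]3C2)CC[C@H]1Br | intermediate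
15 | (1R,2R,4S)-4-[(2S,5R)-5-bromo-2,6,6-trimethyloxan-2-yl]-2-chloro-1-methylcyclohexan-1-ol | CC1(C)O[C@](C)([C@H]2CC[C@@](C)(O)[C@H](Cl)C2)CC[C@H]1Br | intermediate
16 | (3R,6S)-3-bromo-6-[(1S,3R,4R)-4-bromo-3-chloro-4-methylcyclohexyl]-2,2,6-trimethyloxane | CC1(C)O[C@](C)([C@H]2CC[C@@](C)(Br)[C@H](Cl)C2)CC[C@H]1Br | target

Total step count: 10. Longest linear sequence: 10 steps (1 to 16).

Steps most likely to fail

Step 8. The ring closure may take the wrong regiochemical course: 5-exo attack at the secondary carbon would give the oxolane with a tertiary bromide, and the phenol released could erode the ring epoxide. The fallback sets out from 13. Mercuricyclisation with Hg(OAc)2 in THF, which follows Markovnikov orientation, and anion exchange with aqueous KBr would give the 6-endo organomercurial bromo{(3R,6S)-2,2,6-trimethyl-6-[(1S,3S,6R)-6-methyl-7-oxabicyclo[4.1.0]heptan-3-yl]oxan-3-yl}mercury F1, with mercury equatorial by the same chair argument. Bromodemercuration with Br2 and LiBr in pyridine should replace mercury by bromine with retention and comes back to the route at 14.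

Step 10. The tertiary cation may lose a proton (E1) faster than it captures bromide, or the chlorine may not bridge, which would scramble the carbon–bromine centre. The fallback sets out from 15. Dehydration with SOCl2 and pyridine would give the alkene, drawn as its exocyclic isomer (3R,6S)-3-bromo-6-[(1S,3R)-3-chloro-4-methylidenecyclohexyl]-2,2,6-trimethyloxane F2 (an endocyclic isomer converges in the next operation). Ionic Markovnikov hydrobromination (HBr in AcOH, CH2Cl2, −20 °C) should then install the tertiary bromide by axial attack anti to the neighbouring axial chlorine and comes back to the route at 16.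

Step 7. Telescoping may break down through slow transmetalation or protodeboronation of the alkylborane, or through incomplete oxidation of the hindered tertiary boronate. The fallback sets out from 9 and exchanges the roles of the coupling partners. Hydroboration with 9-BBN and iodinolysis (I2, NaOMe) would give the primary iodide 2-{(2R)-4-iodo-2-[(1S,3S,6R)-6-methyl-7-oxabicyclo[4.1.0]heptan-3-yl]butan-2-yl}-4,4,5,5-tetramethyl-1,3,2-dioxaborolane F3. Alkyl–alkenyl Suzuki–Miyaura coupling of F3 with commercial 4,4,5,5-tetramethyl-2-(2-methylprop-1-en-1-yl)-1,3,2-dioxaborolane (Pd(OAc)2, PCy3, K3PO4·H2O, THF) would give 12, and NaOH/H2O2 work-up in the same flask comes back to the route at 13. The two ring bonds are still made in one operation.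

Further compounds
F1 | step 8 | bromo{(3R,6S)-2,2,6-trimethyl-6-[(1S,3S,6R)-6-methyl-7-oxabicyclo[4.1.0]heptan-3-yl]oxan-3-yl}mercury | CC1(C)O[C@](C)([C@H]2CC[C@@]3(C)O[C@H]3C2)CC[C@H]1[Hg]Br
F2 | step 10 | (3R,6S)-3-bromo-6-[(1S,3R)-3-chloro-4-methylidenecyclohexyl]-2,2,6-trimethyloxane | CC1(C)O[C@](C)([C@H]2CCC(=C)[C@H](Cl)C2)CC[C@H]1Br
F3 | step 7 | 2-{(2R)-4-iodo-2-[(1S,3S,6R)-6-methyl-7-oxabicyclo[4.1.0]heptan-3-yl]butan-2-yl}-4,4,5,5-tetramethyl-1,3,2-dioxaborolane | ICC[C@](C)(B1OC(C)(C)C(C)(C)O1)[C@H]1CC[C@@]2(C)O[C@H]2C1
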